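## Structural features

The target 19 is a flavonol: a 4H-chromen-4-one (rings A and C) with a 3,5-dihydroxy-4-methoxyphenyl group (ring B) on C2 and a hydroxyl on C3. Ring A carries C5–OH (hydrogen-bonded to the C4 carbonyl), C6–H, C7–OMe and C8–OH, so C5 and C8 form a hydroquinone pair and the single methyl ether of ring A sits on C7 between C6–H and C8–OH. There is no stereocentre and no stereogenic axis, so the problem is purely regiochemical. The fragile elements are:
- the 5,8-hydroquinone, which air oxidises to the 5,8-quinone;
- the 5,7,8-oxygenation pattern, which strong acid can scramble to the 5,6,7-pattern by ring C opening and reclosure (Wessely–Moser rearrangement);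
- the chelating 3-hydroxy-4-pyranone;
- the five free hydroxyls beside exactly two methyl ethers (C7 and C4').

The real difficulty is ring A, a benzene ring with four oxygen substituents in a fixed pattern of free and methylated positions. Classical flavonoid chemistry must import it as a fully differentiated tetra-oxygenated acetophenone. The key step exploits the fact that C5(OH)–C6(H)=C7(OMe)–C8(OH) is, atom for atom, a ring-opened 4-hydroxy-3-methoxycyclobutenone (C8 the carbinol carbon, C7 the methoxy carbon, C6 the CH, C5 the carbonyl carbon). C8a and C4a are then simply the C6=C5 double bond of a finished 2-aryl-3-oxy-4-pyranone (ring C).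

## Logic of the disconnections

19 to 18. The three O–CH2Ph bonds (O3, O3', O5') are cut. Benzyl is chosen because it leaves under neutral hydrogenolysis, which touches neither the methyl ethers nor the flavonol and avoids the acid that could trigger ring A isomerisation. The forward step must leave the C2=C3 bond and the hydroquinone intact.

18 to 15 (key disconnection). The C4a–C5 bond of ring A is cut and C5 is reconnected to C8, so ring A contracts to the four-membered ring of 15, attached through its carbinol carbon to C6 of the pyranone. In one sentence, ring A is closed last by thermal 4π opening of the hydroxycyclobutenone of 15 to dienylketene 16 and 6π closure onto the pyranone. That sentence does not describe the chalcone route. The gain is that the tetra-oxygenated benzene ring never has to be made or differentiated. The C5/C8 oxygens, the C7 methyl ether and the C6 hydrogen are all read off a four-carbon unit. The forward step demands outward rotation of the hydroxyl in the ring opening, closure of 16 at the pyranone carbon that becomes C4a (via 17), and exclusion of oxygen.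

15 to 10 and 13. The C8–C8a bond (carbinol carbon to pyranone C6) is cut. This divides the molecule into a ring B/ring C half (10) and a four-carbon ring A synthon (13). The forward step needs a carbanion at C6 of 10 (14) and 1,2-addition to the one carbonyl of 13 that is bonded to the methoxy-bearing carbon. That regiochemistry is what places OMe on C7 and not on C6.

13 to 11. The vinylic C–H of 13 is traced back to a C–OMe of 11. A symmetrical commercial squarate replaces an unsymmetrical dione. The forward step must reduce a single carbonyl (to 12) and transpose it with loss of methanol.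

10 to 9 to 7. The O3–benzyl bond is cut first. The C4 carbonyl oxygen of 9 is then traced to a C4–Br bond, and the C5=C6 double bond to a lactol, in 7. The aromatic pyranone becomes a dihydropyranone whose bromine marks the future carbonyl position. The forward step must exchange bromine for oxygen and dehydrate (through 8) without cleaving benzyl ethers.

7 to 5, then to 2 and 3. The ring oxygen–C6 bond of 7 is opened back to a furan (oxidative ring-expansion retron, through 6). The bond between the carbinol carbon and furan C2 is then cut. The carbinol carbon becomes flavonol C2, and furan C2, C3, C4 and C5 become flavonol C3, C4, C4a and C8a. Ring C is thus assembled from an aldehyde and a four-carbon heterocycle, with no acetophenone. The forward steps need metalation of 3 at C2 only (4) and an oxidant that spares the electron-rich arene.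

2 to 1. Two O–benzyl bonds are cut, leading to a commercial aldehyde that already holds the ring B methyl ether in place.

## Other disconnections considered

Alternative 1: The first plan to come to mind cuts O1–C2 and C2–C3. An aldol condensation of the acetophenone 1-[3,6-bis(benzyloxy)-2-hydroxy-4-methoxyphenyl]ethan-1-one A1 with 2 would give the chalcone A2. Alkaline hydrogen peroxide (Algar–Flynn–Oyamada) would then close ring C and install the C3 hydroxyl. The weakness is structural: A1 is itself the hard part of the target, a benzene ring with four differentiated oxygens, and would need its own multi-step synthesis. A 6'-alkoxy group on a 2'-hydroxychalcone also twists the enone and is expected to favour five-membered (aurone) closure over flavonol formation in the oxidative cyclisation. The chosen plan builds the same oxygen pattern from a symmetrical squarate and never has to differentiate phenols on ring A.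

Alternative 2: A Dötz benzannulation would also build ring A on the pyranone. The chromium carbene complex (CO)5Cr=C(OMe)R A3 (zerovalent chromium, R = pyranon-6-yl of 10) would react with methoxyacetylene to form C8–C7, C6–C5 and C5–C4a with insertion of CO. Two features argue against it. The carbene oxygen would end as a C8 methyl ether next to the C7 methyl ether, so a selective demethylation of one of two neighbouring ethers would be required. The usual steric rule for terminal alkynes also puts the alkyne substituent next to the new phenol, which predicts the 5-hydroxy-6,8-dimethoxy isomer A4 and not the 7-methoxy pattern. The cyclobutenone route delivers the correct oxidation level and methylation pattern directly and needs no stoichiometric chromium.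

Alternative 3: The C8–O bond could be made last. Elbs persulfate oxidation (K2S2O8, aqueous KOH) of the 8-unsubstituted flavonol A5, para to the C5 phenol, would give the aryl sulfate A6, and hydrolysis would lead to 18. The plan does not simplify ring construction, since A5 still has to come from a phloroglucinol-type acetophenone by the classical sequence. The persulfate would meet an electron-rich ring B and an enol ether at C3 as competing oxidation sites. Hydrolysis of A6 needs hot acid, the very conditions under which the 5,7,8-pattern can isomerise and benzyl ethers can be lost. The chosen route introduces both hydroquinone oxygens in the ring-forming step and uses no acid afterwards.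

Key step: step 8

Assumption: 1, 3 and 11 are taken as purchasable; 5, 7, 15 and 17 are racemic (7 also a lactol epimer mixture), and all their stereocentres become sp2 before 19, so no stereocontrol is needed.

## Steps

Step 1
Reactants: 1 3,5-dihydroxy-4-methoxybenzaldehyde
Product: 2 3,5-bis(benzyloxy)-4-methoxybenzaldehyde
Conditions: BnBr (2.3 equiv), K2CO3, DMF, 60 °C
Reagents that add atoms: benzyl bromide, BrCc1ccccc1
Why: Williamson ether synthesis on two equivalent phenols; the aldehyde and the methyl ether are inert to carbonate base.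

Step 2
Reactants: 3 3-bromofuran; 2 3,5-bis(benzyloxy)-4-methoxybenzaldehyde
Product: 5 rac-[3,5-bis(benzyloxy)-4-methoxyphenyl](3-bromofuran-2-yl)methanol, via 3-bromo-2-lithiofuran 4 (not isolated)
Conditions: LiN(iPr)2, THF, −78 °C; then 2, −78 °C; then H2O
Reagents that add atoms: none
Why: Directed lithiation of 3-bromofuran occurs at C2 (flanked by the ring oxygen and bromine) without halogen scrambling at −78 °C, and the furyllithium adds 1,2 to the aldehyde. The carbinol centre is formed racemic and becomes sp2 in step 4.

Step 3
Reactants: 5 rac-[3,5-bis(benzyloxy)-4-methoxyphenyl](3-bromofuran-2-yl)methanol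
Product: 7 2-[3,5-bis(benzyloxy)-4-methoxyphenyl]-4-bromo-6-hydroxy-2H-pyran-3(6H)-one, via ring-opened keto enal 6 (not isolated)
Conditions: mCPBA, CH2Cl2, 0 °C
Reagents that add atoms: mCPBA, OOC(=O)c1cccc(Cl)c1
Why: Achmatowicz rearrangement: peracid oxidation of the furan unmasks keto enal 6, whose carbinol oxygen closes onto the aldehyde to give the pyranone lactol. The furan bromine ends on C4, where it marks the future carbonyl, and the electron-rich arene is not attacked by the peracid at 0 °C. 7 is a racemic mixture of lactol epimers, which is inconsequential.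

Step 4
Reactants: 7 2-[3,5-bis(benzyloxy)-4-methoxyphenyl]-4-bromo-6-hydroxy-2H-pyran-3(6H)-one
Product: 9 2-[3,5-bis(benzyloxy)-4-methoxyphenyl]-3-hydroxy-4H-pyran-4-one, via 4-bromo-3-hydroxypyrylium cation 8 (not isolated)
Conditions: 0.5 M aq H2SO4, 1,4-dioxane, 80 °C
Reagents that add atoms: water, O
Why: Acid-promoted enolisation of the C3 ketone towards C2 and loss of the C6 hydroxyl aromatise the ring to pyrylium 8. Water then adds at C4 and expels bromide (addition–elimination), the hydrolytic aromatisation of 4-halo-6-hydroxy-2H-pyran-3(6H)-ones used to make maltol-type 3-hydroxy-4-pyranones. Both stereocentres of 7 vanish and aryl benzyl ethers tolerate hot dilute aqueous acid.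

Step 5
Reactants: 9 2-[3,5-bis(benzyloxy)-4-methoxyphenyl]-3-hydroxy-4H-pyran-4-one
Product: 10 3-(benzyloxy)-2-[3,5-bis(benzyloxy)-4-methoxyphenyl]-4H-pyran-4-one
Conditions: BnBr, K2CO3, DMF, 50 °C
Reagents that add atoms: benzyl bromide, BrCc1ccccc1
Why: Williamson O-alkylation of the acidic enolic hydroxyl, as routinely done for maltol and kojic acid. It removes the only acidic proton before the metalation of step 7.

Step 6
Reactants: 11 3,4-dimethoxycyclobut-3-ene-1,2-dione (dimethyl squarate)
Product: 13 3-methoxycyclobut-3-ene-1,2-dione, via 4-hydroxy-2,3-dimethoxycyclobut-2-en-1-one 12 (not isolated)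
Conditions: LiAlH(OtBu)3, THF, −78 °C; then 6 M HCl, CH2Cl2, 25 °C
Reagents that add atoms: water, O
Why: The hindered hydride adds once, 1,2, to a carbonyl of the symmetrical squarate. In acid the carbinol of 12 ionises to a methoxy-stabilised cyclobutenyl cation, water adds at the methoxy-bearing terminus and methanol leaves. This reduction and allylic transposition is the established route to alkyl semisquarates.

Step 7
Reactants: 10 3-(benzyloxy)-2-[3,5-bis(benzyloxy)-4-methoxyphenyl]-4H-pyran-4-one; 13 3-methoxycyclobut-3-ene-1,2-dione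
Product: 15 rac-4-{5-(benzyloxy)-6-[3,5-bis(benzyloxy)-4-methoxyphenyl]-4-oxo-4H-pyran-2-yl}-4-hydroxy-3-methoxycyclobut-2-en-1-one, via 6-lithiopyranone 14 (not isolated)
Conditions: lithium 2,2,6,6-tetramethylpiperidide (from n-BuLi and 2,2,6,6-tetramethylpiperidine), THF, −78 °C; cannulate into 13, THF, −78 °C; AcOH, −78 °C
Reagents that add atoms: none
Why: The hindered lithium amide removes the only C–H next to the ring oxygen (C6–H; C2 is blocked by the aryl group), as in C2-lithiation of 3-substituted chromones. The vinyllithium adds 1,2 to the ketone of 13 that is bonded to the methoxy-bearing carbon, because the other carbonyl is deactivated as a vinylogous ester; this is the normal regiochemistry of organolithium additions to alkoxycyclobutenediones. The carbinol stereocentre is racemic and is erased in step 8.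

Step 8
Reactants: 15 rac-4-{5-(benzyloxy)-6-[3,5-bis(benzyloxy)-4-methoxyphenyl]-4-oxo-4H-pyran-2-yl}-4-hydroxy-3-methoxycyclobut-2-en-1-one
Product: 18 3-(benzyloxy)-2-[3,5-bis(benzyloxy)-4-methoxyphenyl]-5,8-dihydroxy-7-methoxy-4H-chromen-4-one, via (Z)-dienylketene 16 (not isolated), via 4aH-chromene-4,5-dione tautomer 17 (not isolated)
Conditions: degassed p-xylene, 130 °C, argon
Reagents that add atoms: none
Why: This is a Moore rearrangement of a 4-hydroxy-4-(hetero)arylcyclobutenone, the closest known reaction type. Heat opens the C1–C4 bond of the cyclobutenone in a conrotatory 4π electrocyclic reaction; the hydroxyl, as the donor substituent, rotates outward, so the pyranonyl group turns inward and ketene 16 has the (Z) geometry with the ketene carbon beside pyranone C5. A thermal disrotatory 6π electrocyclisation then joins the electrophilic ketene carbon to pyranone C5, the nucleophilic α-carbon of the vinylogous ester, and closes six-membered ring A as dienone 17; the weak aromaticity of the 4-pyranone makes this closure less costly than onto a benzene ring. Tautomerisation of the C4a hydrogen to oxygen aromatises ring A to the 5,8-hydroquinone 18, whose new C5 hydroxyl is held by a hydrogen bond to the C4 carbonyl. No stereocentre survives, since the carbinol carbon of 15 and C4a of 17 both become sp2. Regiochemistry is fixed by the substrate: the only carbon neighbour of the attachment point is C5 (the other neighbour is the ring oxygen), and the cyclobutenone already carries H and OMe on the carbons that become C6 and C7. The required torquoselectivity rests on the free hydroxyl, and exclusion of oxygen keeps 18 from going on to the 5,8-quinone.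

Step 9
Reactants: 18 3-(benzyloxy)-2-[3,5-bis(benzyloxy)-4-methoxyphenyl]-5,8-dihydroxy-7-methoxy-4H-chromen-4-one
Product: 19 2-(3,5-dihydroxy-4-methoxyphenyl)-3,5,8-trihydroxy-7-methoxy-4H-chromen-4-one
Conditions: H2 (1 atm), 10% Pd/C, EtOAc/MeOH, 25 °C; work-up under argon
Reagents that add atoms: none
Why: Catalytic hydrogenolysis cleaves the three benzyl ethers, while the tetrasubstituted C2=C3 bond of the flavonol and the two methyl ethers are inert. The neutral conditions avoid acid-induced isomerisation of ring A, and the inert work-up protects the hydroquinone.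

## Compound list

1 | 3,5-dihydroxy-4-methoxybenzaldehyde | COc1c(O)cc(C=O)cc1O | starting material
2 | 3,5-bis(benzyloxy)-4-methoxybenzaldehyde | COc1c(OCc2ccccc2)cc(C=O)cc1OCc1ccccc1 | intermediate
3 | 3-bromofuran | Brc1ccoc1 | starting material
4 | 3-bromo-2-lithiofuran | [Li]c1occc1Br | intermediate
5 | rac-[3,5-bis(benzyloxy)-4-methoxyphenyl](3-bromofuran-2-yl)methanol | COc1c(OCc2ccccc2)cc(C(O)c2occc2Br)cc1OCc1ccccc1 | intermediate
6 | (2E)-5-[3,5-bis(benzyloxy)-4-methoxyphenyl]-3-bromo-5-hydroxy-4-oxopent-2-enal (racemic) | O=C/C=C(/Br)C(=O)C(O)c1cc(OCc2ccccc2)c(OC)c(OCc2ccccc2)c1 | intermediate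
7 | 2-[3,5-bis(benzyloxy)-4-methoxyphenyl]-4-bromo-6-hydroxy-2H-pyran-3(6H)-one (racemic, lactol epimers) | OC1C=C(Br)C(=O)C(c2cc(OCc3ccccc3)c(OC)c(OCc3ccccc3)c2)O1 | intermediate
8 | 2-[3,5-bis(benzyloxy)-4-methoxyphenyl]-4-bromo-3-hydroxypyrylium | Oc1c(Br)cc[o+]c1-c1cc(OCc2ccccc2)c(OC)c(OCc2ccccc2)c1 | intermediate
9 | 2-[3,5-bis(benzyloxy)-4-methoxyphenyl]-3-hydroxy-4H-pyran-4-one | O=c1ccoc(-c2cc(OCc3ccccc3)c(OC)c(OCc3ccccc3)c2)c1O | intermediate
10 | 3-(benzyloxy)-2-[3,5-bis(benzyloxy)-4-methoxyphenyl]-4H-pyran-4-one | O=c1ccoc(-c2cc(OCc3ccccc3)c(OC)c(OCc3ccccc3)c2)c1OCc1ccccc1 | intermediate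
11 | 3,4-dimethoxycyclobut-3-ene-1,2-dione (dimethyl squarate) | COC1=C(OC)C(=O)C1=O | starting material
12 | 4-hydroxy-2,3-dimethoxycyclobut-2-en-1-one (racemic) | COC1=C(OC)C(=O)C1O | intermediate
13 | 3-methoxycyclobut-3-ene-1,2-dione | COC1=CC(=O)C1=O | intermediate
14 | {5-(benzyloxy)-6-[3,5-bis(benzyloxy)-4-methoxyphenyl]-4-oxo-4H-pyran-2-yl}lithium | [Li]c1cc(=O)c(OCc2ccccc2)c(-c2cc(OCc3ccccc3)c(OC)c(OCc3ccccc3)c2)o1 | intermediate
15 | rac-4-{5-(benzyloxy)-6-[3,5-bis(benzyloxy)-4-methoxyphenyl]-4-oxo-4H-pyran-2-yl}-4-hydroxy-3-methoxycyclobut-2-en-1-one | COC1=CC(=O)C1(O)c1cc(=O)c(OCc2ccccc2)c(-c2cc(OCc3ccccc3)c(OC)c(OCc3ccccc3)c2)o1 | intermediate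
16 | (3Z)-4-{5-(benzyloxy)-6-[3,5-bis(benzyloxy)-4-methoxyphenyl]-4-oxo-4H-pyran-2-yl}-4-hydroxy-3-methoxybuta-1,3-dien-1-one | O=C=C/C(OC)=C(/O)c1cc(=O)c(OCc2ccccc2)c(-c2cc(OCc3ccccc3)c(OC)c(OCc3ccccc3)c2)o1 | intermediate
17 | rac-3-(benzyloxy)-2-[3,5-bis(benzyloxy)-4-methoxyphenyl]-8-hydroxy-7-methoxy-4aH-chromene-4,5-dione | COC1=CC(=O)C2C(=O)C(OCc3ccccc3)=C(c3cc(OCc4ccccc4)c(OC)c(OCc4ccccc4)c3)OC2=C1O | intermediate
18 | 3-(benzyloxy)-2-[3,5-bis(benzyloxy)-4-methoxyphenyl]-5,8-dihydroxy-7-methoxy-4H-chromen-4-one | COc1cc(O)c2c(=O)c(OCc3ccccc3)c(-c3cc(OCc4ccccc4)c(OC)c(OCc4ccccc4)c3)oc2c1O | intermediate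
19 | 2-(3,5-dihydroxy-4-methoxyphenyl)-3,5,8-trihydroxy-7-methoxy-4H-chromen-4-one | COc1cc(O)c2c(=O)c(O)c(-c3cc(O)c(OC)c(O)c3)oc2c1O | target

## Step count and least certain steps

Total: 9 steps. Longest linear sequence: 8 steps (steps 1, 2, 3, 4, 5, 7, 8, 9); step 6 is a one-step side branch.

Step 8 (key step). The ketene may be diverted before ring closure: inward rotation of the hydroxyl followed by lactonisation to a butenolide, or intermolecular trapping and dimerisation of the monosubstituted ketene. The hot hydroquinone may also be oxidised to the quinone by traces of air. The fallback sets out from 15 and masks the carbinol, so that no O–H can add to the ketene and the first product is a mono-silylated hydroquinone that cannot be oxidised to the quinone. Silylation (Et3SiOTf, 2,6-lutidine, CH2Cl2, −78 °C) gives 4-{5-(benzyloxy)-6-[3,5-bis(benzyloxy)-4-methoxyphenyl]-4-oxo-4H-pyran-2-yl}-3-methoxy-4-[(triethylsilyl)oxy]cyclobut-2-en-1-one F1. Thermolysis in p-xylene should give 3-(benzyloxy)-2-[3,5-bis(benzyloxy)-4-methoxyphenyl]-5-hydroxy-7-methoxy-8-[(triethylsilyl)oxy]-4H-chromen-4-one F2. Desilylation with Bu4NF/AcOH in THF comes back to the route at 18.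

Step 7. Three things may go wrong:
- competing metalation at a ring B position next to a benzyloxy group or at a benzylic CH2;
- addition of the lithiated pyranone to the C4 carbonyl of unmetalated 10;
- attack at the wrong site of 13 (conjugate addition, or addition to the vinylogous ester carbonyl, which would move the methoxy group to C6).

The fallback sets out from 10 and generates the nucleophile by halogen–metal exchange in place of deprotonation. Zincation with TMPZnCl·LiCl (TMP = 2,2,6,6-tetramethylpiperidide) in THF at 25 °C gives a zinc species that does not attack the carbonyl. Iodine converts it to 3-(benzyloxy)-2-[3,5-bis(benzyloxy)-4-methoxyphenyl]-6-iodo-4H-pyran-4-one F3. Iodine–magnesium exchange with i-PrMgCl·LiCl at −78 °C then gives a less basic Grignard reagent, and its addition to 13 comes back to the route at 15.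

Step 4. Benzyl ethers may be lost, or the electron-rich aryl lactol may ring-open and polymerise, in hot aqueous acid before the pyrylium is hydrolysed. The fallback sets out from 2 and uses an epoxide, not a bromine, to carry the extra oxidation level:
- 2-Furyllithium (furan, n-BuLi, THF) adds to 2 to give rac-[3,5-bis(benzyloxy)-4-methoxyphenyl](furan-2-yl)methanol F4.
- mCPBA converts it to 2-[3,5-bis(benzyloxy)-4-methoxyphenyl]-6-hydroxy-2H-pyran-3(6H)-one F5.
- HC(OMe)3 with catalytic BF3·OEt2 gives the methyl acetal 2-[3,5-bis(benzyloxy)-4-methoxyphenyl]-6-methoxy-2H-pyran-3(6H)-one F6.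
- Nucleophilic epoxidation (H2O2, NaOH, MeOH, 0 °C), which cannot touch the arene, gives 4-[3,5-bis(benzyloxy)-4-methoxyphenyl]-2-methoxy-3,7-dioxabicyclo[4.1.0]heptan-5-one F7.
- Brief warming with acid isomerises the epoxy ketone and eliminates methanol, and the sequence comes back to the route at 9.

## Further compounds

F1 | step 8 | rac-4-{5-(benzyloxy)-6-[3,5-bis(benzyloxy)-4-methoxyphenyl]-4-oxo-4H-pyran-2-yl}-3-methoxy-4-[(triethylsilyl)oxy]cyclobut-2-en-1-one | CC[Si](CC)(CC)OC1(c2cc(=O)c(OCc3ccccc3)c(-c3cc(OCc4ccccc4)c(OC)c(OCc4ccccc4)c3)o2)C(OC)=CC1=O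
F2 | step 8 | 3-(benzyloxy)-2-[3,5-bis(benzyloxy)-4-methoxyphenyl]-5-hydroxy-7-methoxy-8-[(triethylsilyl)oxy]-4H-chromen-4-one | COc1cc(O)c2c(=O)c(OCc3ccccc3)c(-c3cc(OCc4ccccc4)c(OC)c(OCc4ccccc4)c3)oc2c1O[Si](CC)(CC)CC
F3 | step 7 | 3-(benzyloxy)-2-[3,5-bis(benzyloxy)-4-methoxyphenyl]-6-iodo-4H-pyran-4-one | Ic1cc(=O)c(OCc2ccccc2)c(-c2cc(OCc3ccccc3)c(OC)c(OCc3ccccc3)c2)o1
F4 | step 4 | rac-[3,5-bis(benzyloxy)-4-methoxyphenyl](furan-2-yl)methanol | COc1c(OCc2ccccc2)cc(C(O)c2ccco2)cc1OCc1ccccc1
F5 | step 4 | 2-[3,5-bis(benzyloxy)-4-methoxyphenyl]-6-hydroxy-2H-pyran-3(6H)-one (racemic, lactol epimers) | OC1C=CC(=O)C(c2cc(OCc3ccccc3)c(OC)c(OCc3ccccc3)c2)O1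
F6 | step 4 | 2-[3,5-bis(benzyloxy)-4-methoxyphenyl]-6-methoxy-2H-pyran-3(6H)-one (racemic, acetal epimers) | COC1C=CC(=O)C(c2cc(OCc3ccccc3)c(OC)c(OCc3ccccc3)c2)O1
F7 | step 4 | 4-[3,5-bis(benzyloxy)-4-methoxyphenyl]-2-methoxy-3,7-dioxabicyclo[4.1.0]heptan-5-one (racemic, diastereomer mixture) | COC1OC(c2cc(OCc3ccccc3)c(OC)c(OCc3ccccc3)c2)C(=O)C2OC12
A1 | alternative 1 | 1-[3,6-bis(benzyloxy)-2-hydroxy-4-methoxyphenyl]ethan-1-one | COc1cc(OCc2ccccc2)c(C(C)=O)c(O)c1OCc1ccccc1
A2 | alternative 1 | (2E)-1-[3,6-bis(benzyloxy)-2-hydroxy-4-methoxyphenyl]-3-[3,5-bis(benzyloxy)-4-methoxyphenyl]prop-2-en-1-one | COc1cc(OCc2ccccc2)c(C(=O)/C=C/c2cc(OCc3ccccc3)c(OC)c(OCc3ccccc3)c2)c(O)c1OCc1ccccc1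
A3 | alternative 2 | pentacarbonyl[{5-(benzyloxy)-6-[3,5-bis(benzyloxy)-4-methoxyphenyl]-4-oxo-4H-pyran-2-yl}(methoxy)methylidene]chromium | COC(c1cc(=O)c(OCc2ccccc2)c(-c2cc(OCc3ccccc3)c(OC)c(OCc3ccccc3)c2)o1)=[Cr](=C=O)(=C=O)(=C=O)(=C=O)=C=O
A4 | alternative 2 | 3-(benzyloxy)-2-[3,5-bis(benzyloxy)-4-methoxyphenyl]-5-hydroxy-6,8-dimethoxy-4H-chromen-4-one | COc1cc(OC)c2oc(-c3cc(OCc4ccccc4)c(OC)c(OCc4ccccc4)c3)c(OCc3ccccc3)c(=O)c2c1O
A5 | alternative 3 | 3-(benzyloxy)-2-[3,5-bis(benzyloxy)-4-methoxyphenyl]-5-hydroxy-7-methoxy-4H-chromen-4-one | COc1cc(O)c2c(=O)c(OCc3ccccc3)c(-c3cc(OCc4ccccc4)c(OC)c(OCc4ccccc4)c3)oc2c1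
A6 | alternative 3 | 3-(benzyloxy)-2-[3,5-bis(benzyloxy)-4-methoxyphenyl]-5-hydroxy-7-methoxy-4-oxo-4H-chromen-8-yl hydrogen sulfate | COc1cc(O)c2c(=O)c(OCc3ccccc3)c(-c3cc(OCc4ccccc4)c(OC)c(OCc4ccccc4)c3)oc2c1OS(=O)(=O)O
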